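**Plan**
- Retrosynthesis: the three O–MOM bonds are cut first, then the C3–C4 bond (CH2–C=O) of the pyranone ring, which leads to the achiral aldehyde 13, an aryl 1-arylvinyl ether. Next come the formyl–C4a and prenyl–C8 bonds (two Br/Li exchanges on dibromide 8), then the enol ether C=CH2 (ester methylenation) and the ester C–O bond (phenol 5 + acid 6), and last the C–Br and C–OH bonds back to 2-methylresorcinol.
- Forward: rings A and B are bought as arenes. The phenol oxygen that becomes O1 lies para to the C6 methyl group, so the flanking oxygens O5 and O7 stay equivalent until prenyl and formyl are placed on the two equivalent ortho carbons. The pyranone ring C is the only ring formed, in step 8.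
- Enabling feature: C2 carries both the ring oxygen O1 and the aryl group, and C3 is an unsubstituted CH2 bound to the C4 carbonyl on C4a, ortho to C8a–O1. C2–C3 can therefore be carried as a 1,1-disubstituted enol ether O1–C2(Ar)=C3H2 held beside a formyl group (C4), with no allylic hydrogen and a prochiral C2.
- Stereochemistry: the single stereocentre C2 (S) is created in step 8 by ligand-controlled transfer of the formyl hydrogen via rhodium to one face of the enol ether. The final deprotection is acidic, not basic, so ring opening to the chalcone is avoided.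

Key step: step 8

Assumptions: 4-(methoxymethoxy)benzoic acid 6 is taken as a catalogue compound; the sense of induction of the bisphosphine in step 8 cannot be predicted with certainty, so a first experiment settles the choice of ligand enantiomer.

**Step 1**
Reactants: 1 2-methylresorcinol
Product: 2 1,3-bis(methoxymethoxy)-2-methylbenzene
Conditions: NaH (2.5 equiv), MOMCl (2.4 equiv), DMF, 0 °C → rt
Reagents that add atoms: chloromethyl methyl ether, COCCl
Why: Williamson-type O-alkylation of the bis-phenoxide gives acetal ethers that are stable to base and organolithiums and later chelate the aryllithiums.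

**Step 2**
Reactants: 2 1,3-bis(methoxymethoxy)-2-methylbenzene
Product: 4 3,5-bis(methoxymethoxy)-4-methylphenol, via arylboronate 3 (not isolated)
Conditions: [Ir(OMe)(cod)]2 (1.5 mol %), dtbpy (3 mol %), B2pin2 (1.0 equiv), THF, 80 °C; then 30% H2O2, aq. NaOH, THF, 0 °C → rt
Reagents that add atoms: bis(pinacolato)diboron, CC1(C)OB(OC1(C)C)B1OC(C)(C)C(C)(C)O1 (boron of 3 only); hydrogen peroxide, OO
Why: Sterically controlled iridium-catalysed aromatic C–H borylation should take the only ring C–H not flanked by a substituent (para to the methyl group), and alkaline peroxide oxidation of the C–B bond then gives the phenol that marks the future ring oxygen O1.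

**Step 3**
Reactants: 4 3,5-bis(methoxymethoxy)-4-methylphenol
Product: 5 2,6-dibromo-3,5-bis(methoxymethoxy)-4-methylphenol
Conditions: NBS (2.05 equiv), i-Pr2NH (10 mol %), CH2Cl2, −20 → 0 °C, dark
Reagents that add atoms: N-bromosuccinimide, O=C1CCC(=O)N1Br
Why: Amine-catalysed electrophilic ortho-bromination of the phenol should fill both equivalent ortho positions, each activated by OH and OMOM, the para position being blocked by methyl.

**Step 4**
Reactants: 5 2,6-dibromo-3,5-bis(methoxymethoxy)-4-methylphenol; 6 4-(methoxymethoxy)benzoic acid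
Product: 7 2,6-dibromo-3,5-bis(methoxymethoxy)-4-methylphenyl 4-(methoxymethoxy)benzoate
Conditions: EDC·HCl (1.5 equiv), DMAP (0.3 equiv), CH2Cl2, rt
Reagents that add atoms: none
Why: Steglich-type carbodiimide/DMAP esterification acylates the hindered, acidic phenol under non-acidic conditions that keep all MOM acetals.

**Step 5**
Reactants: 7 2,6-dibromo-3,5-bis(methoxymethoxy)-4-methylphenyl 4-(methoxymethoxy)benzoate
Product: 8 1,3-dibromo-4,6-bis(methoxymethoxy)-2-({1-[4-(methoxymethoxy)phenyl]ethenyl}oxy)-5-methylbenzene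
Conditions: Cp2TiMe2 (3 equiv), toluene, 70 °C, dark; filtration through basic alumina
Reagents that add atoms: dimethyltitanocene (Petasis reagent), [CH3-].[CH3-].[Ti+4].c1cc[cH-]c1.c1cc[cH-]c1
Why: Petasis methylenation (titanium carbene [2+2]/retro-[2+2], as in the Tebbe olefination of aryl benzoates) converts the ester C=O into the 1,1-disubstituted enol ether under neutral conditions that tolerate aryl bromides and MOM ethers.

**Step 6**
Reactants: 8 1,3-dibromo-4,6-bis(methoxymethoxy)-2-({1-[4-(methoxymethoxy)phenyl]ethenyl}oxy)-5-methylbenzene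
Product: 10 1-bromo-4,6-bis(methoxymethoxy)-2-({1-[4-(methoxymethoxy)phenyl]ethenyl}oxy)-5-methyl-3-(3-methylbut-2-en-1-yl)benzene, via aryllithium 9 (not isolated)
Conditions: n-BuLi (1.05 equiv), THF, −78 °C; CuBr·SMe2 (10 mol %), prenyl bromide (1.5 equiv), −78 → 0 °C
Reagents that add atoms: n-butyllithium, [Li]CCCC (lithium of 9 only); prenyl bromide (1-bromo-3-methylbut-2-ene), CC(C)=CCBr
Why: Bromine–lithium exchange on the symmetric dibromide should stop at the mono-aryllithium (a second exchange would build a dianion), which is held by the ortho-OMOM chelate and is allylated at the primary carbon of prenyl bromide in a copper-assisted SN2 reaction.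

**Step 7**
Reactants: 10 1-bromo-4,6-bis(methoxymethoxy)-2-({1-[4-(methoxymethoxy)phenyl]ethenyl}oxy)-5-methyl-3-(3-methylbut-2-en-1-yl)benzene
Product: 13 2,4-bis(methoxymethoxy)-6-({1-[4-(methoxymethoxy)phenyl]ethenyl}oxy)-3-methyl-5-(3-methylbut-2-en-1-yl)benzaldehyde, via aryllithium 11 (not isolated), via lithium hemiaminolate 12 (not isolated)
Conditions: n-BuLi (1.1 equiv), THF, −78 °C; DMF (3 equiv), −78 → 0 °C; H2O/pH 7 buffer; Et3N-deactivated SiO2
Reagents that add atoms: n-butyllithium, [Li]CCCC (lithium of 11 and 12 only); N,N-dimethylformamide, CN(C)C=O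
Why: The second Br/Li exchange at −78 °C should be much faster than any addition of butyllithium to the enol ether, and formylation of the aryllithium with DMF (Bouveault aldehyde synthesis) gives the aldehyde when the hemiaminolate collapses on neutral work-up.

**Step 8**
Reactants: 13 2,4-bis(methoxymethoxy)-6-({1-[4-(methoxymethoxy)phenyl]ethenyl}oxy)-3-methyl-5-(3-methylbut-2-en-1-yl)benzaldehyde
Product: 14 (2S)-5,7-bis(methoxymethoxy)-2-[4-(methoxymethoxy)phenyl]-6-methyl-8-(3-methylbut-2-en-1-yl)-2,3-dihydro-4H-chromen-4-one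
Conditions: [Rh(cod)Cl]2 (2.5 mol %), DTBM-SEGPHOS (5.5 mol %; enantiomer chosen for the (2S) product), NaBArF4 (5 mol %), 1,4-dioxane, 60 °C
Reagents that add atoms: none
Why: Proposed new method: a cationic Rh(I)–bisphosphine complex bound to the enol ether π-bond should insert into the formyl C–H bond to give an acyl–Rh(III) hydride, the O–C(Ar)=CH2 double bond should insert into Rh–H with the hydride going to the aryl- and oxygen-bearing carbon (rhodium to the terminal CH2, since the alternative is a tertiary alkyl–rhodium that would lead to a 2-aryl-2-methylbenzofuran-3-one), and C–C reductive elimination from the seven-membered acyl–alkyl rhodacycle then forms the CH2–C(=O) bond. The closest known reaction type is the Rh-catalysed enantioselective intramolecular hydroacylation of 1,1-disubstituted alkenes (4-substituted pent-4-enals to 3-substituted cyclopentanones, 2-(2-substituted allyl)benzaldehydes to six-membered benzo-fused ketones); an aryl 1-arylvinyl ether has not been used as the alkene partner. The dihydropyranone ring closes in a formal 6-endo-trig mode, the acyl carbon bonding to the distal alkene carbon. The only stereocentre, C2, is created when the hydride is delivered to one enantiotopic face of the enol ether and is controlled by the C2-symmetric ligand alone, the antipode being chosen to give (S). The step needs six-ring over five-ring regioselectivity and must outrun decarbonylation, β-aryloxy elimination from the alkyl–rhodium and acid-type Prins closure to a flavylium ion; the 1,1-disubstitution, the absence of allylic hydrogens (no alkene isomerisation), the flanking prenyl and formyl groups that hold the vinyl group over the aldehyde, the fully substituted ring A (no ortho C–H) and halide-free aprotic conditions are expected to secure this.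

**Step 9**
Reactants: 14 (2S)-5,7-bis(methoxymethoxy)-2-[4-(methoxymethoxy)phenyl]-6-methyl-8-(3-methylbut-2-en-1-yl)-2,3-dihydro-4H-chromen-4-one
Product: 15 (2S)-5,7-dihydroxy-2-(4-hydroxyphenyl)-6-methyl-8-(3-methylbut-2-en-1-yl)-2,3-dihydro-4H-chromen-4-one (6-methyl-8-prenylnaringenin)
Conditions: 3 M HCl in MeOH, 25–40 °C, stopped at full conversion
Reagents that add atoms: none
Why: Acid-catalysed acetal exchange with methanol removes all three MOM groups, the non-basic medium should leave the C2 centre untouched, and the moderate temperature is chosen so that the 7-OH does not add to the prenyl double bond.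

**Compound list**
1 | 2-methylresorcinol | Cc1c(O)cccc1O | starting material
2 | 1,3-bis(methoxymethoxy)-2-methylbenzene | Cc1c(OCOC)cccc1OCOC | intermediate
3 | 2-[3,5-bis(methoxymethoxy)-4-methylphenyl]-4,4,5,5-tetramethyl-1,3,2-dioxaborolane | Cc1c(OCOC)cc(B2OC(C)(C)C(C)(C)O2)cc1OCOC | intermediate
4 | 3,5-bis(methoxymethoxy)-4-methylphenol | Cc1c(OCOC)cc(O)cc1OCOC | intermediate
5 | 2,6-dibromo-3,5-bis(methoxymethoxy)-4-methylphenol | Cc1c(OCOC)c(Br)c(O)c(Br)c1OCOC | intermediate
6 | 4-(methoxymethoxy)benzoic acid | COCOc1ccc(cc1)C(=O)O | starting material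
7 | 2,6-dibromo-3,5-bis(methoxymethoxy)-4-methylphenyl 4-(methoxymethoxy)benzoate | Cc1c(OCOC)c(Br)c(OC(=O)c2ccc(OCOC)cc2)c(Br)c1OCOC | intermediate
8 | 1,3-dibromo-4,6-bis(methoxymethoxy)-2-({1-[4-(methoxymethoxy)phenyl]ethenyl}oxy)-5-methylbenzene | Cc1c(OCOC)c(Br)c(OC(=C)c2ccc(OCOC)cc2)c(Br)c1OCOC | intermediate
9 | [3-bromo-4,6-bis(methoxymethoxy)-2-({1-[4-(methoxymethoxy)phenyl]ethenyl}oxy)-5-methylphenyl]lithium | Cc1c(OCOC)c([Li])c(OC(=C)c2ccc(OCOC)cc2)c(Br)c1OCOC | intermediate
10 | 1-bromo-4,6-bis(methoxymethoxy)-2-({1-[4-(methoxymethoxy)phenyl]ethenyl}oxy)-5-methyl-3-(3-methylbut-2-en-1-yl)benzene | Cc1c(OCOC)c(CC=C(C)C)c(OC(=C)c2ccc(OCOC)cc2)c(Br)c1OCOC | intermediate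
11 | [2,4-bis(methoxymethoxy)-6-({1-[4-(methoxymethoxy)phenyl]ethenyl}oxy)-3-methyl-5-(3-methylbut-2-en-1-yl)phenyl]lithium | Cc1c(OCOC)c(CC=C(C)C)c(OC(=C)c2ccc(OCOC)cc2)c([Li])c1OCOC | intermediate
12 | lithium (dimethylamino)[2,4-bis(methoxymethoxy)-6-({1-[4-(methoxymethoxy)phenyl]ethenyl}oxy)-3-methyl-5-(3-methylbut-2-en-1-yl)phenyl]methanolate | Cc1c(OCOC)c(CC=C(C)C)c(OC(=C)c2ccc(OCOC)cc2)c(C(O[Li])N(C)C)c1OCOC | intermediate
13 | 2,4-bis(methoxymethoxy)-6-({1-[4-(methoxymethoxy)phenyl]ethenyl}oxy)-3-methyl-5-(3-methylbut-2-en-1-yl)benzaldehyde | Cc1c(OCOC)c(CC=C(C)C)c(OC(=C)c2ccc(OCOC)cc2)c(C=O)c1OCOC | intermediate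
14 | (2S)-5,7-bis(methoxymethoxy)-2-[4-(methoxymethoxy)phenyl]-6-methyl-8-(3-methylbut-2-en-1-yl)-2,3-dihydro-4H-chromen-4-one | CC(C)=CCc1c(OCOC)c(C)c(OCOC)c2c1O[C@H](c1ccc(OCOC)cc1)CC2=O | intermediate
15 | (2S)-5,7-dihydroxy-2-(4-hydroxyphenyl)-6-methyl-8-(3-methylbut-2-en-1-yl)-2,3-dihydro-4H-chromen-4-one | CC(C)=CCc1c(O)c(C)c(O)c2c1O[C@H](c1ccc(O)cc1)CC2=O | target

**Totals**
Total step count: 9. Longest linear sequence: 9 steps (1 → 15; acid 6 is bought).

**Steps most likely to fail**

1. Step 8 (proposed new method). The hydride may insert with the opposite regiochemistry and close the five-membered ring, the acyl–rhodium hydride may decarbonylate and deactivate the catalyst, the alkyl–rhodium may undergo β-aryloxy elimination, or face selection may be poor. The fallback uses known chemistry, sets out from bromide 10 and returns at 14.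
   - Br/Li exchange as in step 7 and trapping with N-methoxy-N-methylacetamide should give the methyl ketone 1-[2,4-bis(methoxymethoxy)-6-({1-[4-(methoxymethoxy)phenyl]ethenyl}oxy)-3-methyl-5-(3-methylbut-2-en-1-yl)phenyl]ethan-1-one F1.
   - PPTS in wet THF at rt should hydrolyse only the enol ether and release the 2-hydroxyacetophenone 1-[2-hydroxy-4,6-bis(methoxymethoxy)-5-methyl-3-(3-methylbut-2-en-1-yl)phenyl]ethan-1-one F2.
   - Heating with DMF dimethyl acetal should give the enaminone (E)-3-(dimethylamino)-1-[2-hydroxy-4,6-bis(methoxymethoxy)-5-methyl-3-(3-methylbut-2-en-1-yl)phenyl]prop-2-en-1-one F3, which should close on silica gel with a trace of acetic acid to the chromone 5,7-bis(methoxymethoxy)-6-methyl-8-(3-methylbut-2-en-1-yl)-4H-chromen-4-one F4.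
   - Rhodium-catalysed asymmetric 1,4-addition of commercial 4-(methoxymethoxy)phenylboronic acid to F4 (chiral diene or electron-poor biaryl bisphosphine ligand, aqueous toluene), an established route from chromones to (S)-flavanones, should then give 14.

2. Step 6. The dibromide may exchange twice, the aryllithium may be protonated, or the allylation may occur at the tertiary end of the allyl unit (SN2′) and give the reverse-prenyl isomer. The fallback installs the prenyl group by a sigmatropic route; it sets out from phenol 4 and returns at 10.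
   - One equivalent of NBS at −78 °C should give 2-bromo-3,5-bis(methoxymethoxy)-4-methylphenol F5.
   - Pd(PPh3)4-catalysed O-alkylation with tert-butyl 2-methylbut-3-en-2-yl carbonate should give the tertiary allyl ether 1-bromo-2,4-bis(methoxymethoxy)-3-methyl-6-[(2-methylbut-3-en-2-yl)oxy]benzene F6.
   - Aromatic Claisen rearrangement (N,N-diethylaniline, 110–130 °C) should move the allyl unit with allylic inversion to the only free ortho carbon and give 2-bromo-3,5-bis(methoxymethoxy)-4-methyl-6-(3-methylbut-2-en-1-yl)phenol F7.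
   - Esterification with 6 as in step 4 should give 2-bromo-3,5-bis(methoxymethoxy)-4-methyl-6-(3-methylbut-2-en-1-yl)phenyl 4-(methoxymethoxy)benzoate F8, and Petasis methylenation as in step 5 should give 10.

3. Step 5. The titanium adduct may expel the 2,6-dibromophenoxide (acyl–oxygen cleavage) instead of giving the olefin, the carbonyl flanked by two ortho bromines may react slowly, or the enol ether may hydrolyse during isolation. The fallback avoids the ester; it sets out from phenol 5 and returns at 8.
   - Commercial 4-(methoxymethoxy)benzaldehyde is converted with the Ohira–Bestmann reagent (K2CO3, MeOH) into 1-ethynyl-4-(methoxymethoxy)benzene F9.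
   - Gold(I)-catalysed Markovnikov hydrophenoxylation of F9 with 5 ([(IPr)Au(NTf2)], toluene, 60–80 °C) should give 8 directly.

**Further compounds**
F1 | step 8 | 1-[2,4-bis(methoxymethoxy)-6-({1-[4-(methoxymethoxy)phenyl]ethenyl}oxy)-3-methyl-5-(3-methylbut-2-en-1-yl)phenyl]ethan-1-one | Cc1c(OCOC)c(CC=C(C)C)c(OC(=C)c2ccc(OCOC)cc2)c(C(C)=O)c1OCOC
F2 | step 8 | 1-[2-hydroxy-4,6-bis(methoxymethoxy)-5-methyl-3-(3-methylbut-2-en-1-yl)phenyl]ethan-1-one | CC(=O)c1c(O)c(CC=C(C)C)c(OCOC)c(C)c1OCOC
F3 | step 8 | (E)-3-(dimethylamino)-1-[2-hydroxy-4,6-bis(methoxymethoxy)-5-methyl-3-(3-methylbut-2-en-1-yl)phenyl]prop-2-en-1-one | CN(C)/C=C/C(=O)c1c(O)c(CC=C(C)C)c(OCOC)c(C)c1OCOC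
F4 | step 8 | 5,7-bis(methoxymethoxy)-6-methyl-8-(3-methylbut-2-en-1-yl)-4H-chromen-4-one | CC(C)=CCc1c(OCOC)c(C)c(OCOC)c2c1OC=CC2=O
F5 | step 6 | 2-bromo-3,5-bis(methoxymethoxy)-4-methylphenol | Cc1c(OCOC)cc(O)c(Br)c1OCOC
F6 | step 6 | 1-bromo-2,4-bis(methoxymethoxy)-3-methyl-6-[(2-methylbut-3-en-2-yl)oxy]benzene | Cc1c(OCOC)cc(OC(C)(C)C=C)c(Br)c1OCOC
F7 | step 6 | 2-bromo-3,5-bis(methoxymethoxy)-4-methyl-6-(3-methylbut-2-en-1-yl)phenol | Cc1c(OCOC)c(CC=C(C)C)c(O)c(Br)c1OCOC
F8 | step 6 | 2-bromo-3,5-bis(methoxymethoxy)-4-methyl-6-(3-methylbut-2-en-1-yl)phenyl 4-(methoxymethoxy)benzoate | Cc1c(OCOC)c(CC=C(C)C)c(OC(=O)c2ccc(OCOC)cc2)c(Br)c1OCOC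
F9 | step 5 | 1-ethynyl-4-(methoxymethoxy)benzene | C#Cc1ccc(OCOC)cc1
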